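Watch the electrophile. It is charged below the nucleophile, and its balance is short: whatever fraction of the charge is no longer electrophile sits in target or in what follows from it. We therefore ask how fast the fraction left falls.

| flask | electrophile | nucleophile | free base | remark | time |
|---|---|---|---|---|---|
| Thursday's | 0.25 M | 1.2 equiv | 1.2 equiv | run made earlier |  |
| Saturday's | 0.25 M | 1.2 equiv | 6.3 equiv | run made earlier |  |
| east | 0.25 M | 1.20 equiv | 1.00 equiv |  | 10 d |
| south-east | 0.25 M | 1.20 equiv | 2.00 equiv |  | 10 d |
| north-west | 0.25 M | 1.20 equiv | 4.00 equiv |  | 10 d |

- Thursday's (time / d: electrophile / %, target / %): 0.417: 72.6, 17.8; 0.625: 63.7, 20.1; 1.04: 50.5, 21.7; 1.67: 38.2, 19.9; 3.00: 21.8, 20.4; 5.00: 10.4, 21.7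
- Saturday's (time / d: electrophile / %, target / %): 0.833: 54.0, 22.9; 1.67: 34.7, 23.0; 2.50: 23.3, 20.8; 3.00: 18.8, 21.4; 4.00: 12.6, 21.3; 5.00: 9.2, 21.2

(scatter of a reading: 0.5 percentage points)

1. part of the electrophile that has reacted at the end, east
2. part of the electrophile that has reacted at the end, south-east
3. part of the electrophile that has reacted at the end, north-west
4. what raising the equivalents of free base from its lowest to its highest value here does to the part of the electrophile that has reacted (changes below 5 percentage points count as none) (no change / it rises / it falls)

We read the runs as a ladder of time scales. On the first rung stands the free base: Saturday's run held 5.25 times the free base of Thursday's, yet at 5.00 d the fractions of electrophile left in these two runs differ by 1.2 percentage points. On the next rung, target in Thursday's run reads between 19.9 % and 21.7 % from 1.04 d to 5.00 d, so over that stretch it is made about as fast as it is lost, while the electrophile falls from 50.5 % to 10.4 %. The last rung is the electrophile itself. Saturday's fall from 12.6 % at 4.00 d to 9.2 % at 5.00 d gives the late half-life, the time in which the fraction left halves near the end of a run: 2.20 d, a reading that carries the scatter. The time still to run is 2.27 such half-lives. Holding that half-life, our own reckoning gives 97.8 % reacted from Thursday's last reading, for east, and 98.1 % from Saturday's, for north-west.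

The forecast says 96.5 %, 97 % and 97.2 %, with no change, on the ground “so base has only a slight effect”; its east figure stands below our 97.8 %.

The simulation gives 97.6 %, 98.1 % and 98.3 %: no change, the move from east to north-west being 0.62 points against a margin of 5 points.

    acid set free + free base ⇌ salt of the base (K = 11000 L mol⁻¹, k = 3.62 L mol⁻¹ h⁻¹)
    target → over-reaction product (k = 2.97 × 10⁻⁵ h⁻¹)
    target ⇌ isomer of the product (K = 2.54, k = 0.0621 h⁻¹)
    electrophile + nucleophile → acid set free + target (k = 0.129 L mol⁻¹ h⁻¹)
    electrophile + target → side product (k = 0.0481 L mol⁻¹ h⁻¹)
    nucleophile + acid set free ⇌ protonated nucleophile, settled at all times (K = 74.8 L mol⁻¹)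

In south-east the electrophile falls from 9.47 % at 5.00 d to 1.86 % at 10.0 d, a half-life of 2.13 d beside our 2.20 d, and at 10.0 d the step to target uses electrophile 3.9 times as fast as the step to side product. In a flask like south-east but charged with 0.480 equiv of nucleophile, the limiting reagent there, 2.20 d counted from the start gives 4.31 % left, but that flask holds 38.2 % of electrophile with 1.87 % of its nucleophile remaining.

The data were generated by integration from invented constants.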